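**Retrosynthetic overview**
1. Lettering: rings A to G run from the 2,4,6-trihydroxyphenyl end to the 3,4,5-trihydroxyphenoxy end. On ring D, D1 holds the oxygen to ring C, D2 is the only CH, D3 to D5 hold hydroxyls, and D6 holds the oxygen to ring E.
2. Decisive feature: ring D has five adjacent C–O carbons (D3-D4-D5-D6-D1), and its ortho pair D6/D1 carries both trimer arms. This pattern is too crowded and too electron-rich for substitution on an arene, so ring D is built last from small unsaturated pieces.
3. Key disconnection (bonds D2–D3 and D1–D6, Danheiser benzannulation): D1–D2 come from the ethynyl ether of the permethylated A–C trimer. D3–D6 come from a 2-aryloxy-3,4-dimethoxycyclobutenone that carries the permethylated E–G trimer.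
4. Each arm grows from purchased arenes by a repeated pair of steps: Ullmann etherification with a para-bromobenzaldehyde, then Baeyer–Villiger exchange of CHO for OH. The E–G phenol enters the four-membered ring through squaric acid methyl ester chloride, because an aryloxide cannot expel methoxide from dimethyl squarate.
5. Ring order: A–C and E–G (bought, joined by ether bonds), cyclobutene (bought), then ring D in the key step. Sixteen methyl ethers are cleaved at the end.

Key step: step 15

Remark on the chemistry: the target has no stereocentre. The sp3 carbon of the cyclobutenones is carried racemic and disappears when ring D aromatises. The six numbered starting materials are assumed to be catalogue chemicals.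

**Step 1**
Reactants: 1 2,4,6-trimethoxyphenol (ring A); 2 4-bromo-2,6-dimethoxybenzaldehyde (source of rings B and C)
Product: 3 ring A–B aldehyde [2,6-dimethoxy-4-(2,4,6-trimethoxyphenoxy)benzaldehyde]
Conditions: CuI (10 mol %), picolinic acid (20 mol %), K3PO4 (2 equiv), DMSO, 90 °C, Ar
Reagents that add atoms: none
Why: Ligand-accelerated Ullmann diaryl ether synthesis; the CuI/picolinic acid system accepts 2,6-disubstituted phenols, and the C–Br bond of 2 lies between two CH positions and is activated by the para formyl group.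

**Step 2**
Reactants: 3 ring A–B aldehyde
Product: 5 ring A–B phenol [2,6-dimethoxy-4-(2,4,6-trimethoxyphenoxy)phenol], via aryl formate 4 (not isolated)
Conditions: mCPBA (1.2 equiv), CH2Cl2, 0 °C to rt; aq Na2S2O3/NaHCO3 wash; crude formate, K2CO3 (0.2 equiv), MeOH, rt, Ar
Reagents that add atoms: mCPBA, O=C(OO)c1cccc(Cl)c1
Why: Baeyer–Villiger oxidation in which the 2,4,6-trioxygenated aryl group migrates in preference to hydrogen, and the formate shields the oxidation-prone phenol from the peracid until mild methanolysis releases it.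

**Step 3**
Reactants: 5 ring A–B phenol; 2 4-bromo-2,6-dimethoxybenzaldehyde
Product: 6 ring A–C aldehyde [4-[2,6-dimethoxy-4-(2,4,6-trimethoxyphenoxy)phenoxy]-2,6-dimethoxybenzaldehyde]
Conditions: CuI (10 mol %), picolinic acid (20 mol %), K3PO4 (2 equiv), DMSO, 90 °C, Ar
Reagents that add atoms: none
Why: Same Ullmann etherification as in step 1, a 2,6-dimethoxyphenol again meeting an unhindered, formyl-activated C–Br bond.

**Step 4**
Reactants: 6 ring A–C aldehyde
Product: 8 ring A–C trimer phenol [4-[2,6-dimethoxy-4-(2,4,6-trimethoxyphenoxy)phenoxy]-2,6-dimethoxyphenol], via aryl formate 7 (not isolated)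
Conditions: mCPBA (1.2 equiv), CH2Cl2, 0 °C to rt; aq Na2S2O3/NaHCO3 wash; crude formate, K2CO3 (0.2 equiv), MeOH, rt, Ar
Reagents that add atoms: mCPBA, O=C(OO)c1cccc(Cl)c1
Why: Baeyer–Villiger oxidation and formate methanolysis as in step 2, the migrating ring C having the same 2,6-dimethoxy-4-aryloxy pattern.

**Step 5**
Reactants: 8 ring A–C trimer phenol; 9 trichloroethylene
Product: 11 (E)-1,2-dichlorovinyl ether of the A–C trimer, via dichloroacetylene 10 (not isolated)
Conditions: K2CO3 (2 equiv), 9 (2 equiv), DMF, 70 °C, Ar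
Reagents that add atoms: none
Why: Elimination–addition, the first stage of the trichloroethylene route to ynol ethers: base removes HCl from 9, and the phenoxide adds anti to the small linear dichloroacetylene, which a hindered phenoxide can still reach and which sets the E geometry.

**Step 6**
Reactants: 11 (E)-1,2-dichlorovinyl ether
Product: 14 ethynyl ether of the A–C trimer, via chloroethynyl ether 12 (not isolated), via lithium acetylide 13 (not isolated)
Conditions: n-BuLi (2.5 equiv), THF, −78 to −40 °C; then H2O/THF, −78 to 0 °C; short plug of basic alumina, used at once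
Reagents that add atoms: none
Why: Second stage of the trichloroethylene route: deprotonation with β-elimination gives the chloroalkyne, chlorine–lithium exchange gives the acetylide and protonation gives the terminal ynol ether, while any stray ring lithiation is undone by the same quench.

**Step 7**
Reactants: 15 3,4,5-trimethoxyphenol (ring G); 16 4-bromo-3,5-dimethoxybenzaldehyde (source of rings F and E)
Product: 17 ring F–G aldehyde [3,5-dimethoxy-4-(3,4,5-trimethoxyphenoxy)benzaldehyde]
Conditions: CuI (20 mol %), picolinic acid (40 mol %), K3PO4 (2 equiv), DMSO, 110 °C, Ar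
Reagents that add atoms: none
Why: Ullmann diaryl ether synthesis with the roles reversed: the phenol is unhindered and nucleophilic, and the C–Br bond, though flanked by two methoxy groups, is activated by the para formyl group.

**Step 8**
Reactants: 17 ring F–G aldehyde
Product: 19 ring F–G phenol [3,5-dimethoxy-4-(3,4,5-trimethoxyphenoxy)phenol], via aryl formate 18 (not isolated)
Conditions: mCPBA (1.3 equiv), CH2Cl2, rt to 40 °C; aq Na2S2O3/NaHCO3 wash; crude formate, K2CO3 (0.2 equiv), MeOH, rt, Ar
Reagents that add atoms: mCPBA, O=C(OO)c1cccc(Cl)c1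
Why: Baeyer–Villiger oxidation and formate methanolysis, the established passage from 4-aryloxybenzaldehydes to 4-aryloxyphenols, with aryl migration supported by the para oxygen donor.

**Step 9**
Reactants: 19 ring F–G phenol; 16 4-bromo-3,5-dimethoxybenzaldehyde
Product: 20 ring E–G aldehyde [4-[3,5-dimethoxy-4-(3,4,5-trimethoxyphenoxy)phenoxy]-3,5-dimethoxybenzaldehyde]
Conditions: CuI (20 mol %), picolinic acid (40 mol %), K3PO4 (2 equiv), DMSO, 110 °C, Ar
Reagents that add atoms: none
Why: Same Ullmann etherification as in step 7, since the phenolic carbon of 19 again lies between two CH positions.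

**Step 10**
Reactants: 20 ring E–G aldehyde
Product: 22 ring E–G trimer phenol [4-[3,5-dimethoxy-4-(3,4,5-trimethoxyphenoxy)phenoxy]-3,5-dimethoxyphenol], via aryl formate 21 (not isolated)
Conditions: mCPBA (1.3 equiv), CH2Cl2, rt to 40 °C; aq Na2S2O3/NaHCO3 wash; crude formate, K2CO3 (0.2 equiv), MeOH, rt, Ar
Reagents that add atoms: mCPBA, O=C(OO)c1cccc(Cl)c1
Why: Baeyer–Villiger oxidation and formate methanolysis as in step 8, on the same 3,5-dimethoxy-4-aryloxybenzaldehyde pattern.

**Step 11**
Reactants: 23 squaryl dichloride (3,4-dichlorocyclobut-3-ene-1,2-dione)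
Product: 24 squaric acid methyl ester chloride (3-chloro-4-methoxycyclobut-3-ene-1,2-dione)
Conditions: MeOH (1.0 equiv), CH2Cl2, 0 °C to rt
Reagents that add atoms: methanol, CO
Why: Addition–elimination at a vinylogous acid chloride; one equivalent of methanol exchanges only the first chloride, because the methoxy donor then deactivates the ring toward a second attack.

**Step 12**
Reactants: 22 ring E–G trimer phenol; 24 squaric acid methyl ester chloride
Product: 26 mixed aryl methyl squarate (3-aryloxy-4-methoxycyclobut-3-ene-1,2-dione; aryl = E–G trimer bound through E1), via sodium phenoxide 25 (not isolated)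
Conditions: NaH (1.05 equiv), THF, 0 °C; then cannulated into 24 (1.1 equiv), THF, −78 to −20 °C
Reagents that add atoms: none
Why: Addition–elimination at the chlorine-bearing vinylogous acyl carbon, where chloride is by far the best leaving group, so the aryloxy group stays in place once installed.

**Step 13**
Reactants: 26 mixed aryl methyl squarate
Product: 27 racemic 2-aryloxy-4-hydroxy-3-methoxycyclobut-2-en-1-one
Conditions: LiAlH(OtBu)3 (1.05 equiv), THF, −78 °C; then H2O (4 equiv) in THF, −78 to 0 °C, filtration through Celite, no acid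
Reagents that add atoms: none
Why: 1,2-Reduction of a squarate diester with LiAlH(OtBu)3, the known route to 4-hydroxy-2,3-dialkoxycyclobutenones; hydride should attack the carbonyl next to C–OMe, which is the vinylogous ester of the weaker aryloxy donor and the less shielded one, and the new carbinol centre is formed racemic because nothing in 26 biases the two faces.

**Step 14**
Reactants: 27 racemic 2-aryloxy-4-hydroxy-3-methoxycyclobut-2-en-1-one
Product: 28 racemic 2-aryloxy-3,4-dimethoxycyclobut-2-en-1-one
Conditions: MeI (10 equiv), Ag2O (2 equiv), 4 Å molecular sieves, CH2Cl2, rt, dark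
Reagents that add atoms: iodomethane, CI
Why: Purdie methylation, the usual near-neutral O-methylation of 4-hydroxycyclobutenones, which avoids both acid-induced loss of methanol to a cyclobutenedione and alkoxide-triggered ring opening.

**Step 15**
Reactants: 14 ethynyl ether of the A–C trimer; 28 racemic 2-aryloxy-3,4-dimethoxycyclobut-2-en-1-one
Product: 33 heptamer with free D3 hydroxyl and sixteen methyl ethers, via vinylketene 29 (not isolated), via 4-vinylcyclobutenone 30 (not isolated), via dienylketene 31 (not isolated), via cyclohexadienone 32 (not isolated)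
Conditions: 14 (1.5 equiv), PhMe (0.5 M in 28), 80 °C then 110 °C, sealed tube, Ar
Reagents that add atoms: none
Why: Heating opens 28 by conrotatory 4π cleavage of its C1–C4 bond, the C4 methoxy group turning outward, to aryloxy(vinyl)ketene 29, which ynol ether 14 traps in a [2+2] cycloaddition to give 4-vinylcyclobutenone 30. A second 4π opening of 30, with the aryloxy donor turning outward and the vinyl group inward, gives dienylketene 31, and ring D closes by thermal 6π electrocyclisation of 31 (bond D3–D4) to cyclohexadienone 32, which tautomerises to phenol 33. This is the Danheiser benzannulation of a cyclobutenone with an alkynyl ether, the closest known cases being alkyl-substituted cyclobutenones with alkoxy- and siloxyacetylenes, so the fully oxygenated pair used here stretches the scope in substitution only. One regiochemical outcome is needed: the unsubstituted, nucleophilic alkyne carbon must bond to the ketene carbonyl carbon (D2–D3) and the oxygen-bearing alkyne carbon to the ketene α-carbon (D1–D6), which the oxygen lone pair of 14 enforces, the more so as the two ortho methoxy groups twist ring C out of conjugation; this places the D1 aryloxy group meta to the D3 hydroxyl and ortho to the D6 aryloxy group. Capture of 29 must also outrun ketene dimerisation and acylation of 33, which is helped by the reversible opening of 28 (low standing ketene concentration), by excess 14 at high concentration and by the absence of β-hydrogens in 14, which rules out retro-ene loss of the alkyne. No stereocentre is set, since the racemic centres of 28, 30 and 32 vanish on aromatisation.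

**Step 16**
Reactants: 33 heptamer with free D3 hydroxyl and sixteen methyl ethers
Product: 34 target CNP0304148.0
Conditions: BBr3 (1 M in CH2Cl2, 40 equiv), CH2Cl2, −78 °C to rt, Ar; then H2O, 0 °C; degassed solvents throughout isolation
Reagents that add atoms: none
Why: Lewis acid-mediated aryl methyl ether cleavage, in which BBr3 binds each methoxy oxygen and bromide removes the methyl group by SN2, whereas the six diaryl ether oxygens offer no sp3 carbon and stay intact.

**Compound list**
1 | 2,4,6-trimethoxyphenol | COc1cc(OC)c(O)c(OC)c1 | starting material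
2 | 4-bromo-2,6-dimethoxybenzaldehyde | COc1cc(Br)cc(OC)c1C=O | starting material
3 | ring A–B aldehyde | COc1cc(OC)c(Oc2cc(OC)c(C=O)c(OC)c2)c(OC)c1 | intermediate
4 | ring A–B aryl formate | COc1cc(OC)c(Oc2cc(OC)c(OC=O)c(OC)c2)c(OC)c1 | intermediate
5 | ring A–B phenol | COc1cc(OC)c(Oc2cc(OC)c(O)c(OC)c2)c(OC)c1 | intermediate
6 | ring A–C aldehyde | COc1cc(OC)c(Oc2cc(OC)c(Oc3cc(OC)c(C=O)c(OC)c3)c(OC)c2)c(OC)c1 | intermediate
7 | ring A–C aryl formate | COc1cc(OC)c(Oc2cc(OC)c(Oc3cc(OC)c(OC=O)c(OC)c3)c(OC)c2)c(OC)c1 | intermediate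
8 | ring A–C trimer phenol | COc1cc(OC)c(Oc2cc(OC)c(Oc3cc(OC)c(O)c(OC)c3)c(OC)c2)c(OC)c1 | intermediate
9 | trichloroethylene | ClC=C(Cl)Cl | starting material
10 | dichloroacetylene | ClC#CCl | intermediate
11 | (E)-1,2-dichlorovinyl ether of the A–C trimer | COc1cc(OC)c(Oc2cc(OC)c(Oc3cc(OC)c(O/C(Cl)=C\Cl)c(OC)c3)c(OC)c2)c(OC)c1 | intermediate
12 | chloroethynyl ether of the A–C trimer | COc1cc(OC)c(Oc2cc(OC)c(Oc3cc(OC)c(OC#CCl)c(OC)c3)c(OC)c2)c(OC)c1 | intermediate
13 | lithium aryloxyacetylide of the A–C trimer | COc1cc(OC)c(Oc2cc(OC)c(Oc3cc(OC)c(OC#C[Li])c(OC)c3)c(OC)c2)c(OC)c1 | intermediate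
14 | ethynyl ether of the A–C trimer | COc1cc(OC)c(Oc2cc(OC)c(Oc3cc(OC)c(OC#C)c(OC)c3)c(OC)c2)c(OC)c1 | intermediate
15 | 3,4,5-trimethoxyphenol | COc1cc(O)cc(OC)c1OC | starting material
16 | 4-bromo-3,5-dimethoxybenzaldehyde | COc1cc(C=O)cc(OC)c1Br | starting material
17 | ring F–G aldehyde | COc1cc(Oc2c(OC)cc(C=O)cc2OC)cc(OC)c1OC | intermediate
18 | ring F–G aryl formate | COc1cc(Oc2c(OC)cc(OC=O)cc2OC)cc(OC)c1OC | intermediate
19 | ring F–G phenol | COc1cc(Oc2c(OC)cc(O)cc2OC)cc(OC)c1OC | intermediate
20 | ring E–G aldehyde | COc1cc(Oc2c(OC)cc(Oc3c(OC)cc(C=O)cc3OC)cc2OC)cc(OC)c1OC | intermediate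
21 | ring E–G aryl formate | COc1cc(Oc2c(OC)cc(Oc3c(OC)cc(OC=O)cc3OC)cc2OC)cc(OC)c1OC | intermediate
22 | ring E–G trimer phenol | COc1cc(Oc2c(OC)cc(Oc3c(OC)cc(O)cc3OC)cc2OC)cc(OC)c1OC | intermediate
23 | squaryl dichloride | O=C1C(Cl)=C(Cl)C1=O | starting material
24 | 3-chloro-4-methoxycyclobut-3-ene-1,2-dione | COC1=C(Cl)C(=O)C1=O | intermediate
25 | sodium phenoxide of the E–G trimer | [Na+].[O-]c1cc(OC)c(Oc2cc(OC)c(Oc3cc(OC)c(OC)c(OC)c3)c(OC)c2)c(OC)c1 | intermediate
26 | 3-aryloxy-4-methoxycyclobut-3-ene-1,2-dione (aryl = E–G trimer) | COC1=C(Oc2cc(OC)c(Oc3cc(OC)c(Oc4cc(OC)c(OC)c(OC)c4)c(OC)c3)c(OC)c2)C(=O)C1=O | intermediate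
27 | racemic 2-aryloxy-4-hydroxy-3-methoxycyclobut-2-en-1-one | COC1=C(Oc2cc(OC)c(Oc3cc(OC)c(Oc4cc(OC)c(OC)c(OC)c4)c(OC)c3)c(OC)c2)C(=O)C1O | intermediate
28 | racemic 2-aryloxy-3,4-dimethoxycyclobut-2-en-1-one | O=C1C(Oc2cc(OC)c(Oc3cc(OC)c(Oc4cc(OC)c(OC)c(OC)c4)c(OC)c3)c(OC)c2)=C(OC)C1OC | intermediate
29 | aryloxy[(Z)-1,2-dimethoxyvinyl]ketene | O=C=C(Oc1cc(OC)c(Oc2cc(OC)c(Oc3cc(OC)c(OC)c(OC)c3)c(OC)c2)c(OC)c1)/C(OC)=C/OC | intermediate
30 | racemic 3,4-bis(aryloxy)-4-(1,2-dimethoxyvinyl)cyclobut-2-en-1-one | O=C1C=C(Oc2c(OC)cc(Oc3c(OC)cc(Oc4c(OC)cc(OC)cc4OC)cc3OC)cc2OC)C1(Oc2cc(OC)c(Oc3cc(OC)c(Oc4cc(OC)c(OC)c(OC)c4)c(OC)c3)c(OC)c2)/C(OC)=C/OC | intermediate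
31 | dienylketene with ketene and vinyl termini cis | O=C=C/C(Oc1c(OC)cc(Oc2c(OC)cc(Oc3c(OC)cc(OC)cc3OC)cc2OC)cc1OC)=C(Oc1cc(OC)c(Oc2cc(OC)c(Oc3cc(OC)c(OC)c(OC)c3)c(OC)c2)c(OC)c1)\C(OC)=C\OC | intermediate
32 | racemic 3,4-bis(aryloxy)-5,6-dimethoxycyclohexa-2,4-dien-1-one | O=C1C=C(Oc2c(OC)cc(Oc3c(OC)cc(Oc4c(OC)cc(OC)cc4OC)cc3OC)cc2OC)C(Oc2cc(OC)c(Oc3cc(OC)c(Oc4cc(OC)c(OC)c(OC)c4)c(OC)c3)c(OC)c2)=C(OC)C1OC | intermediate
33 | heptamer with free D3 hydroxyl and sixteen methyl ethers | COc1cc(OC)c(Oc2cc(OC)c(Oc3cc(OC)c(Oc4cc(O)c(OC)c(OC)c4Oc4cc(OC)c(Oc5cc(OC)c(Oc6cc(OC)c(OC)c(OC)c6)c(OC)c5)c(OC)c4)c(OC)c3)c(OC)c2)c(OC)c1 | intermediate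
34 | CNP0304148.0 | Oc1cc(O)c(Oc2cc(O)c(Oc3cc(O)c(Oc4cc(O)c(O)c(O)c4Oc4cc(O)c(Oc5cc(O)c(Oc6cc(O)c(O)c(O)c6)c(O)c5)c(O)c4)c(O)c3)c(O)c2)c(O)c1 | target

**Totals**
Total step count: 16.
Longest linear sequence: 9 steps (7, 8, 9, 10, 12, 13, 14, 15, 16). The A–C arm contributes 8 (1 to 6, 15, 16).

**Three steps most likely to fail**

Step 15. Capture of the hindered, doubly substituted ketene may be too slow. Ketene dimerisation, acylation of the newly formed phenol by the ketene, or thermal polymerisation of the terminal ynol ether could then consume the partners.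
- The fallback gives up ring construction and puts both arms on a preformed ring D by two Ullmann etherifications, ordered by the higher reactivity of C–I over C–Br. It sets out from 22 and 8 and rejoins the route at 34.
- Commercial 5-bromo-1,2,3-trimethoxybenzene is iodinated (NIS, cat. TFA, MeCN) at one of its two equivalent free positions to give 1-bromo-2-iodo-3,4,5-trimethoxybenzene F1.
- CuI/picolinic acid/K3PO4 coupling with 22 should engage the iodide first and give the ring D–G tetramer bromide F2.
- A second coupling of the same kind with hindered phenol 8 at the remaining C–Br bond gives the fully methylated heptamer F3.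
- BBr3 under the conditions of step 16 then cleaves seventeen methyl ethers to give 34.

Step 13. Discrimination between the two carbonyl groups may be poor, or attack at the aryloxy-bearing ring carbon may expel the aryloxide.
- The fallback removes the regiochemical question by symmetry. It sets out from 22 and 23 and rejoins the route at 27.
- Two equivalents of phenoxide 25 (from 22) and squaryl dichloride 23 (THF, −78 to 0 °C) give the symmetrical bis(aryl) squarate F4, whose two carbonyl groups are equivalent.
- LiAlH(OtBu)3 then gives the racemic 2,3-bis(aryloxy)-4-hydroxycyclobutenone F5.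
- Methanol with catalytic iPr2NEt (THF/MeOH, 0 °C) exchanges only the β-aryloxy group. Addition–elimination is possible only at the β-carbon of the enone, and aryloxide leaves more readily than methoxide. This gives 27 and returns one equivalent of 22 for reuse.

Step 16. Cleavage may stop short when partly cleaved borates precipitate, and the pyrogallol-type rings D and G may oxidise in air during isolation of the free polyphenol.
- The fallback replaces direct isolation by a derivatise, purify and release sequence. It sets out from 33 and rejoins the route at 34.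
- The crude BBr3 product is peracetylated without purification (Ac2O, pyridine, rt) to the heptadecaacetate F6. This neutral, air-stable compound can be chromatographed free of under-cleaved material, which can be resubmitted.
- Acid-catalysed transesterification (cat. AcCl in degassed MeOH, rt to 40 °C) then releases 34 under non-oxidising conditions.

**Further compounds**
F1 | step 15 | 1-bromo-2-iodo-3,4,5-trimethoxybenzene | COc1cc(Br)c(I)c(OC)c1OC
F2 | step 15 | ring D–G tetramer bromide (D1 bromide, D6 ether to E1) | COc1cc(Br)c(Oc2cc(OC)c(Oc3cc(OC)c(Oc4cc(OC)c(OC)c(OC)c4)c(OC)c3)c(OC)c2)c(OC)c1OC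
F3 | step 15 | fully methylated heptamer (seventeen methyl ethers) | COc1cc(OC)c(Oc2cc(OC)c(Oc3cc(OC)c(Oc4cc(OC)c(OC)c(OC)c4Oc4cc(OC)c(Oc5cc(OC)c(Oc6cc(OC)c(OC)c(OC)c6)c(OC)c5)c(OC)c4)c(OC)c3)c(OC)c2)c(OC)c1
F4 | step 13 | symmetrical bis(aryl) squarate (aryl = E–G trimer) | O=C1C(=O)C(Oc2cc(OC)c(Oc3cc(OC)c(Oc4cc(OC)c(OC)c(OC)c4)c(OC)c3)c(OC)c2)=C1Oc1cc(OC)c(Oc2cc(OC)c(Oc3cc(OC)c(OC)c(OC)c3)c(OC)c2)c(OC)c1
F5 | step 13 | racemic 2,3-bis(aryloxy)-4-hydroxycyclobut-2-en-1-one | O=C1C(Oc2cc(OC)c(Oc3cc(OC)c(Oc4cc(OC)c(OC)c(OC)c4)c(OC)c3)c(OC)c2)=C(Oc2cc(OC)c(Oc3cc(OC)c(Oc4cc(OC)c(OC)c(OC)c4)c(OC)c3)c(OC)c2)C1O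
F6 | step 16 | heptadecaacetate of the target | CC(=O)Oc1cc(OC(C)=O)c(Oc2cc(OC(C)=O)c(Oc3cc(OC(C)=O)c(Oc4cc(OC(C)=O)c(OC(C)=O)c(OC(C)=O)c4Oc4cc(OC(C)=O)c(Oc5cc(OC(C)=O)c(Oc6cc(OC(C)=O)c(OC(C)=O)c(OC(C)=O)c6)c(OC(C)=O)c5)c(OC(C)=O)c4)c(OC(C)=O)c3)c(OC(C)=O)c2)c(OC(C)=O)c1
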